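**Retrosynthetic overview**
1. C12–C13 bond and the C12 carbinol: organocatalytic Morita–Baylis–Hillman coupling of furan-2(5H)-one (bought ring) with the C11–C12 aldehyde of the decalin, as the last step.
2. Decalin: one cationic cascade from an enantioenriched epoxy dienyl allylsilane. Ring A closes first (epoxide opening at C4), then ring B (allylsilane termination gives the C8 exocyclic methylene).
3. Epoxy polyene: C5–C6 Negishi coupling of an epoxy iodoalkene with a homoallylic zinc reagent.
4. Epoxide (first stereocentres, C3 and C4): Shi epoxidation of an achiral Z-allylic silyl ether, itself made by carboalumination–iodination and a Z-selective Wittig reaction.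
5. Allylsilane: nickel-catalysed ring opening of a 5-alkyl-2,3-dihydrofuran with Me3SiCH2MgCl (retention of geometry).

Assumption: locants C1–C20 in the text are labdane locants (C3 secondary carbinol; C4 quaternary carbon with C18 methyl and C19 CH2OH; C8=C17 exocyclic alkene; C12 side-chain carbinol), and compounds 1, 6, 10, 11 and 22 are taken as catalogue chemicals.

**Route**

Step 1
Reactants: 1 5-chloropent-1-yne
Product: 3 (1E)-5-chloro-1-iodo-2-methylpent-1-ene, via alkenylalane 2 (not isolated)
Conditions: AlMe3 (2.5 equiv), Cp2ZrCl2 (20 mol%), CH2Cl2, 0 °C to rt; then I2, THF, −30 °C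
Reagents that add atoms: trimethylaluminium C[Al](C)C; iodine II
Why: Negishi zirconium-catalysed carboalumination adds Me–Al syn and regioselectively across the terminal alkyne, and iodinolysis of the C–Al bond with retention fixes the E geometry of the later C5=C10 alkene while the alkyl chloride is inert.

Step 2
Reactants: 3 (1E)-5-chloro-1-iodo-2-methylpent-1-ene
Product: 5 [(4E)-5-iodo-4-methylpent-4-en-1-yl]triphenylphosphonium iodide, via diiodide 4 (not isolated)
Conditions: NaI (2 equiv), PPh3 (1.2 equiv), MeCN, reflux, 36 h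
Reagents that add atoms: sodium iodide [Na+].[I-]; triphenylphosphine c1ccc(cc1)P(c1ccccc1)c1ccccc1
Why: Finkelstein exchange gives the primary iodide in the flask, which quaternises PPh3 by SN2 substitution, whereas the iodoalkene cannot react.

Step 3
Reactants: 5 [(4E)-5-iodo-4-methylpent-4-en-1-yl]triphenylphosphonium iodide; 6 1-{[tert-butyl(dimethyl)silyl]oxy}propan-2-one
Product: 8 tert-butyl{[(2Z,6E)-7-iodo-2,6-dimethylhepta-2,6-dien-1-yl]oxy}dimethylsilane, via ylide 7 (not isolated)
Conditions: NaN(SiMe3)2 (1.0 equiv), THF, −78 to 0 °C; then 6, −78 °C to rt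
Reagents that add atoms: none
Why: Wittig olefination of an α-silyloxy ketone with a non-stabilised ylide is Z-selective for the trisubstituted allylic ether, placing CH2OSi cis to the chain, which is the geometry that later makes C19 axial.

Step 4
Reactants: 8 tert-butyl{[(2Z,6E)-7-iodo-2,6-dimethylhepta-2,6-dien-1-yl]oxy}dimethylsilane
Product: 9 tert-butyl{[(2S,3R)-3-[(3E)-4-iodo-3-methylbut-3-en-1-yl]-2-methyloxiran-2-yl]methoxy}dimethylsilane
Conditions: 1,2:4,5-di-O-isopropylidene-β-D-erythro-2,3-hexodiulo-2,6-pyranose (30 mol%), Oxone (2KHSO5·KHSO4·K2SO4), K2CO3, Bu4NHSO4, MeCN/CH2(OMe)2/aq. Na2B4O7 buffer (pH 10.5), 0 °C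
Reagents that add atoms: potassium peroxymonosulfate [K+].[O-]S(=O)(=O)OO
Why: Shi asymmetric epoxidation, in which the chiral dioxirane from the D-fructose-derived ketone attacks only the electron-richer trisubstituted alkene (the iodoalkene is deactivated) through the spiro transition state, giving C3 as R and, by syn-stereospecific oxygen transfer to the Z alkene, C4 as S (first stereocentres, expected about 90% ee).

Step 5
Reactants: 10 2,3-dihydrofuran; 11 2-chloroethyl trifluoromethanesulfonate
Product: 13 5-(2-chloroethyl)-2,3-dihydrofuran, via 5-lithio-2,3-dihydrofuran 12 (not isolated)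
Conditions: t-BuLi (1.05 equiv), THF/pentane, −78 to 0 °C; then 11, −78 °C to rt
Reagents that add atoms: none
Why: α-lithiation of the cyclic enol ether followed by SN2 alkylation at the primary triflate, which reacts far faster than the chloride and cannot undergo halogen–metal exchange.

Step 6
Reactants: 13 5-(2-chloroethyl)-2,3-dihydrofuran
Product: 15 tert-butyl{[(3Z)-6-chloro-4-[(trimethylsilyl)methyl]hex-3-en-1-yl]oxy}dimethylsilane, via magnesium alkoxide 14 (not isolated)
Conditions: Me3SiCH2MgCl (2.5 equiv), NiCl2(PPh3)2 (5 mol%), toluene/Et2O, 70 °C; then imidazole, t-BuMe2SiCl, DMF, rt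
Reagents that add atoms: (trimethylsilyl)methylmagnesium chloride C[Si](C)(C)C[Mg]Cl; tert-butyldimethylsilyl chloride CC(C)(C)[Si](C)(C)Cl
Why: Wenkert-type nickel-catalysed Kumada coupling, in which zerovalent nickel inserts into the vinylic C–O bond and the β-hydrogen-free Grignard reagent couples with retention, so CH2SiMe3 ends cis to the CH2CH2O arm, and the freed alkoxide is silylated in the same pot.

Step 7
Reactants: 15 tert-butyl{[(3Z)-6-chloro-4-[(trimethylsilyl)methyl]hex-3-en-1-yl]oxy}dimethylsilane; 9 tert-butyl{[(2S,3R)-3-[(3E)-4-iodo-3-methylbut-3-en-1-yl]-2-methyloxiran-2-yl]methoxy}dimethylsilane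
Product: 18 tert-butyl{[(2S,3R)-3-[(3E,7Z)-10-{[tert-butyl(dimethyl)silyl]oxy}-3-methyl-7-[(trimethylsilyl)methyl]deca-3,7-dien-1-yl]-2-methyloxiran-2-yl]methoxy}dimethylsilane, via Grignard reagent 16 (not isolated), via organozinc chloride 17 (not isolated)
Conditions: Mg, THF, 50 °C; ZnCl2, 0 °C; then 9, [1,1'-bis(diphenylphosphino)ferrocene]PdCl2 (5 mol%), THF, rt
Reagents that add atoms: none
Why: Negishi sp3–sp2 cross-coupling is stereoretentive at the iodoalkene (E C5=C10), and the alkylzinc reagent leaves the epoxide, the silyl ethers and the allylsilane untouched.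

Step 8
Reactants: 18 epoxy dienyl allylsilane (name as above)
Product: 19 (1R,2R,4aS,5R,8aS)-1-({[tert-butyl(dimethyl)silyl]oxy}methyl)-5-(2-{[tert-butyl(dimethyl)silyl]oxy}ethyl)-1,4a-dimethyl-6-methylidenedecahydronaphthalen-2-ol
Conditions: MeAlCl2 (1.5 equiv), CH2Cl2, −78 °C, 1 h; then Et3N, aq. NaHCO3
Reagents that add atoms: none
Why: Lewis-acid epoxy-polyene cyclisation with allylsilane termination, in which anti opening of the epoxide at tertiary C4 by the E alkene through a chair–chair transition state closes ring A and then ring B, so that C3 keeps its configuration (equatorial OH), C4 is inverted (the Z CH2OSi group becomes axial), C5/C10 become trans-fused, the C9 side chain becomes equatorial as dictated by the C8=C9 geometry, and loss of the silyl group places the alkene at C8(17).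

Step 9
Reactants: 19 bis-silyl ether (name as above)
Product: 20 (1R,2R,4aS,5R,8aS)-5-(2-hydroxyethyl)-1-(hydroxymethyl)-1,4a-dimethyl-6-methylidenedecahydronaphthalen-2-ol
Conditions: Bu4NF (4 equiv), THF, 40 °C
Reagents that add atoms: none
Why: fluoride-mediated desilylation removes both silyl ethers and touches no stereocentre.

Step 10
Reactants: 20 triol (name as above)
Product: 21 2-[(1R,4aS,5R,6R,8aS)-6-hydroxy-5-(hydroxymethyl)-5,8a-dimethyl-2-methylidenedecahydronaphthalen-1-yl]acetaldehyde
Conditions: (2,2,6,6-tetramethylpiperidin-1-yl)oxyl (10 mol%), PhI(OAc)2 (1.1 equiv), CH2Cl2, 0 °C to rt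
Reagents that add atoms: none
Why: oxoammonium-mediated alcohol oxidation is strongly sensitive to steric hindrance, so the unhindered primary C12 alcohol is oxidised in preference to the neopentyl axial C19 alcohol and the secondary C3 alcohol, and it stops at the aldehyde.

Step 11
Reactants: 21 diol aldehyde (name as above); 22 furan-2(5H)-one
Product: 23 3-{(1R)-1-hydroxy-2-[(1R,4aS,5R,6R,8aS)-6-hydroxy-5-(hydroxymethyl)-5,8a-dimethyl-2-methylidenedecahydronaphthalen-1-yl]ethyl}furan-2(5H)-one (target)
Conditions: 22 (3 equiv), PEt3 (30 mol%), 3,3'-bis[3,5-bis(trifluoromethyl)phenyl]-5,5',6,6',7,7',8,8'-octahydro-1,1'-bi-2-naphthol (15 mol%, the enantiomer that furnishes C12 as R), THF, −10 °C, 72 h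
Reagents that add atoms: none
Why: Proposed new method: a chiral-diol/trialkylphosphine co-catalysed Morita–Baylis–Hillman reaction that uses furan-2(5H)-one as the activated alkene and sets a carbinol centre on a complex β-branched aliphatic aldehyde by catalyst control; PEt3 adds 1,4 to 22 to give a phosphonium lactone enolate, the diol hydrogen-bonds this enolate and the aldehyde so that C–C bond formation occurs on the Si face (C12 R; the remote C9 centre gives little 1,3-induction, and the diol enantiomer that delivers this sense is fixed in a first screen), and proton transfer with E1cB loss of PEt3 restores the endocyclic C13=C14 alkene; the closest known reactions are the chiral-diol/trialkylphosphine Morita–Baylis–Hillman reaction of cyclohexenone with aliphatic aldehydes and the achiral Lewis-base version with butenolides.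

**Compound list**
1 | 5-chloropent-1-yne | C#CCCCCl | starting material
2 | [(1E)-5-chloro-2-methylpent-1-en-1-yl]dimethylalane | C[Al](C)/C=C(\C)CCCCl | intermediate
3 | (1E)-5-chloro-1-iodo-2-methylpent-1-ene | I/C=C(\C)CCCCl | intermediate
4 | (1E)-1,5-diiodo-2-methylpent-1-ene | I/C=C(\C)CCCI | intermediate
5 | [(4E)-5-iodo-4-methylpent-4-en-1-yl]triphenylphosphonium iodide | I/C=C(\C)CCC[P+](c1ccccc1)(c1ccccc1)c1ccccc1.[I-] | intermediate
6 | 1-{[tert-butyl(dimethyl)silyl]oxy}propan-2-one | CC(=O)CO[Si](C)(C)C(C)(C)C | starting material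
7 | [(4E)-5-iodo-4-methylpent-4-en-1-ylidene]triphenylphosphorane | I/C=C(\C)CCC=P(c1ccccc1)(c1ccccc1)c1ccccc1 | intermediate
8 | tert-butyl{[(2Z,6E)-7-iodo-2,6-dimethylhepta-2,6-dien-1-yl]oxy}dimethylsilane | CC(C)(C)[Si](C)(C)OC/C(C)=C\CC/C(C)=C/I | intermediate
9 | tert-butyl{[(2S,3R)-3-[(3E)-4-iodo-3-methylbut-3-en-1-yl]-2-methyloxiran-2-yl]methoxy}dimethylsilane | CC(C)(C)[Si](C)(C)OC[C@]1(C)O[C@@H]1CC/C(C)=C/I | intermediate
10 | 2,3-dihydrofuran | C1=COCC1 | starting material
11 | 2-chloroethyl trifluoromethanesulfonate | ClCCOS(=O)(=O)C(F)(F)F | starting material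
12 | (4,5-dihydrofuran-2-yl)lithium | [Li]C1=CCCO1 | intermediate
13 | 5-(2-chloroethyl)-2,3-dihydrofuran | ClCCC1=CCCO1 | intermediate
14 | chloromagnesium (3Z)-6-chloro-4-[(trimethylsilyl)methyl]hex-3-en-1-olate | C[Si](C)(C)C/C(CCCl)=C\CCO[Mg]Cl | intermediate
15 | tert-butyl{[(3Z)-6-chloro-4-[(trimethylsilyl)methyl]hex-3-en-1-yl]oxy}dimethylsilane | C[Si](C)(C)C/C(CCCl)=C\CCO[Si](C)(C)C(C)(C)C | intermediate
16 | {(3Z)-6-{[tert-butyl(dimethyl)silyl]oxy}-3-[(trimethylsilyl)methyl]hex-3-en-1-yl}magnesium chloride | Cl[Mg]CC/C(C[Si](C)(C)C)=C/CCO[Si](C)(C)C(C)(C)C | intermediate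
17 | {(3Z)-6-{[tert-butyl(dimethyl)silyl]oxy}-3-[(trimethylsilyl)methyl]hex-3-en-1-yl}zinc chloride | Cl[Zn]CC/C(C[Si](C)(C)C)=C/CCO[Si](C)(C)C(C)(C)C | intermediate
18 | tert-butyl{[(2S,3R)-3-[(3E,7Z)-10-{[tert-butyl(dimethyl)silyl]oxy}-3-methyl-7-[(trimethylsilyl)methyl]deca-3,7-dien-1-yl]-2-methyloxiran-2-yl]methoxy}dimethylsilane | CC(C)(C)[Si](C)(C)OC[C@]1(C)O[C@@H]1CC/C(C)=C/CC/C(C[Si](C)(C)C)=C/CCO[Si](C)(C)C(C)(C)C | intermediate
19 | (1R,2R,4aS,5R,8aS)-1-({[tert-butyl(dimethyl)silyl]oxy}methyl)-5-(2-{[tert-butyl(dimethyl)silyl]oxy}ethyl)-1,4a-dimethyl-6-methylidenedecahydronaphthalen-2-ol | C=C1CC[C@@H]2[C@](C)(CO[Si](C)(C)C(C)(C)C)[C@H](O)CC[C@@]2(C)[C@@H]1CCO[Si](C)(C)C(C)(C)C | intermediate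
20 | (1R,2R,4aS,5R,8aS)-5-(2-hydroxyethyl)-1-(hydroxymethyl)-1,4a-dimethyl-6-methylidenedecahydronaphthalen-2-ol | C=C1CC[C@@H]2[C@](C)(CO)[C@H](O)CC[C@@]2(C)[C@@H]1CCO | intermediate
21 | 2-[(1R,4aS,5R,6R,8aS)-6-hydroxy-5-(hydroxymethyl)-5,8a-dimethyl-2-methylidenedecahydronaphthalen-1-yl]acetaldehyde | C=C1CC[C@@H]2[C@](C)(CO)[C@H](O)CC[C@@]2(C)[C@@H]1CC=O | intermediate
22 | furan-2(5H)-one | O=C1OCC=C1 | starting material
23 | 3-{(1R)-1-hydroxy-2-[(1R,4aS,5R,6R,8aS)-6-hydroxy-5-(hydroxymethyl)-5,8a-dimethyl-2-methylidenedecahydronaphthalen-1-yl]ethyl}furan-2(5H)-one | C=C1CC[C@@H]2[C@](C)(CO)[C@H](O)CC[C@@]2(C)[C@@H]1C[C@@H](O)C1=CCOC1=O | target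

**Step count**
Total: 11 steps (isolated products 3, 5, 8, 9, 13, 15, 18, 19, 20, 21, 23).
Longest linear sequence: 9 steps (1 → 3 → 5 → 8 → 9 → 18 → 19 → 20 → 21 → 23).
The roughly 10% of the minor enantiomer left by step 4 is turned by the catalyst-controlled step 11 into a diastereomer, which is removed by chromatography.

**Three steps most likely to fail**

Step 11 (the proposed reaction). Likely failure modes are phosphine-induced dimerisation of 22, attack through the γ-position of the butenolide, oxa-Michael addition of the free diol, or poor control at C12. The fallback uses known chemistry, sets out from 21 and comes back at 23. The lithium enolate of 3-(phenylselanyl)oxolan-2-one (LiN(i-Pr)2, 3.5 equiv so that the two alkoxides are covered, THF, −78 °C) is added to the aldehyde in a plain aldol reaction. This gives 3-{(1R)-1-hydroxy-2-[(1R,4aS,5R,6R,8aS)-6-hydroxy-5-(hydroxymethyl)-5,8a-dimethyl-2-methylidenedecahydronaphthalen-1-yl]ethyl}-3-(phenylselanyl)oxolan-2-one F6, together with its carbinol epimer. Oxidation with H2O2/pyridine at 0 °C and selenoxide syn-elimination, which avoids the carbinol hydrogen, gives the endocyclic butenolide 23. The C12 epimers are separated by chromatography.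

Step 8 (cascade cyclisation). Likely failure modes are a hydride shift or semipinacol pathway at the inductively deactivated C4, protodesilylation of the allylsilane, or arrest after ring A. The fallback changes the terminating group and the way C17 is brought in; it sets out from 13 (with 9) and comes back at 20. Compound 13 is converted directly to its zinc reagent (Mg; ZnCl2) and coupled with 9 under the conditions of step 7, giving tert-butyl{[(2S,3R)-3-[(3E)-6-(4,5-dihydrofuran-2-yl)-3-methylhex-3-en-1-yl]-2-methyloxiran-2-yl]methoxy}dimethylsilane F1, in which the cyclic enol ether is the terminator. MeAlCl2 at −78 °C closes rings A and B onto the enol ether. Aqueous work-up hydrolyses the oxocarbenium ion to (1S,4aS,5R,6R,8aR)-5-({[tert-butyl(dimethyl)silyl]oxy}methyl)-6-hydroxy-1-(2-hydroxyethyl)-5,8a-dimethyloctahydronaphthalen-2(1H)-one F2, whose C9 centre equilibrates to the equatorial side chain. Wittig methylenation with excess Ph3P=CH2 gives (1R,2R,4aS,5R,8aS)-1-({[tert-butyl(dimethyl)silyl]oxy}methyl)-5-(2-hydroxyethyl)-1,4a-dimethyl-6-methylidenedecahydronaphthalen-2-ol F3, and Bu4NF gives 20.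

Step 10 (chemoselective oxidation). The likely failure mode is competing oxidation of the C19 alcohol, followed by retro-aldol loss. The fallback replaces steric discrimination by protection; it sets out from 20 and comes back at 21. 2,2-Dimethoxypropane with pyridinium p-toluenesulfonate ties up the 1,3-diol selectively as the 3,19-O-isopropylidene acetal of 20 F4. Dess–Martin periodinane oxidises the remaining C12 alcohol to the 3,19-O-isopropylidene acetal of 21 F5. Aqueous acetic acid (80%, rt) removes the acetal to give 21.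

**Further compounds**
F1 | step 8 | tert-butyl{[(2S,3R)-3-[(3E)-6-(4,5-dihydrofuran-2-yl)-3-methylhex-3-en-1-yl]-2-methyloxiran-2-yl]methoxy}dimethylsilane | CC(C)(C)[Si](C)(C)OC[C@]1(C)O[C@@H]1CC/C(C)=C/CCC2=CCCO2
F2 | step 8 | (1S,4aS,5R,6R,8aR)-5-({[tert-butyl(dimethyl)silyl]oxy}methyl)-6-hydroxy-1-(2-hydroxyethyl)-5,8a-dimethyloctahydronaphthalen-2(1H)-one | O=C1CC[C@@H]2[C@](C)(CO[Si](C)(C)C(C)(C)C)[C@H](O)CC[C@@]2(C)[C@@H]1CCO
F3 | step 8 | (1R,2R,4aS,5R,8aS)-1-({[tert-butyl(dimethyl)silyl]oxy}methyl)-5-(2-hydroxyethyl)-1,4a-dimethyl-6-methylidenedecahydronaphthalen-2-ol | C=C1CC[C@@H]2[C@](C)(CO[Si](C)(C)C(C)(C)C)[C@H](O)CC[C@@]2(C)[C@@H]1CCO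
F4 | step 10 | 3,19-O-isopropylidene acetal of 20 (2,2-dimethyl-1,3-dioxane across O3 and O19; free C12 alcohol) | C=C1CC[C@@H]2[C@]3(C)COC(C)(C)O[C@@H]3CC[C@@]2(C)[C@@H]1CCO
F5 | step 10 | 3,19-O-isopropylidene acetal of 21 (2,2-dimethyl-1,3-dioxane across O3 and O19; C12 aldehyde) | C=C1CC[C@@H]2[C@]3(C)COC(C)(C)O[C@@H]3CC[C@@]2(C)[C@@H]1CC=O
F6 | step 11 | 3-{(1R)-1-hydroxy-2-[(1R,4aS,5R,6R,8aS)-6-hydroxy-5-(hydroxymethyl)-5,8a-dimethyl-2-methylidenedecahydronaphthalen-1-yl]ethyl}-3-(phenylselanyl)oxolan-2-one (both epimers at the selenium-bearing carbon) | C=C1CC[C@@H]2[C@](C)(CO)[C@H](O)CC[C@@]2(C)[C@@H]1C[C@@H](O)C1([Se]c2ccccc2)CCOC1=O
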